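**Retrosynthetic overview**
1. The target comes from its tetra-MOM ether by one acid-catalysed global deprotection, so no base is used once C2 is set.
2. The C2–C1' bond is cut. An enantioselective, dearomatising 1,4-arylation of a flat 8-prenyl-5,7-dioxygenated chromone (benzo-γ-pyrone) with the ring B boronic acid joins both halves and sets the only stereocentre. No chalcone or oxa-Michael step is involved.
3. The chromone comes from a one-carbon annulation (DMF-DMA) of 3-prenylphloroacetophenone bis-MOM ether. That ketone comes from mirror-symmetric phloroacetophenone and prenyl bromide by a symmetry-breaking C-prenylation through a dienone.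
4. The boronic acid comes from a sterically controlled C–H borylation of 3-prenylcatechol bis-MOM ether. That ether comes from mirror-symmetric catechol by MOM protection, directed ortho-lithiation and prenylation.
5. Ring order: rings A and B are bought. Ring C is closed first as an aromatic pyrone (step 3) and dearomatised to the chiral dihydropyranone in step 7.

Assumption: the sense of induction in step 7 is taken from the (S)-BINAP/cyclohexenone model (same ring topology); the ligand is sold in both forms, so the configuration of 14 would be checked by CD and the antipode used if needed.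

Step 1
Reactants: 1 phloroacetophenone (2,4,6-trihydroxyacetophenone); 2 prenyl bromide (1-bromo-3-methylbut-2-ene)
Product: 4 1-[2,4,6-trihydroxy-3-(3-methylbut-2-en-1-yl)phenyl]ethan-1-one (3-prenylphloroacetophenone), via prenyl cyclohexadienone 3 (not isolated)
Conditions: KOH (1.0 equiv), H2O, 0 °C; 2 (0.8 equiv) added slowly, 0 °C to rt, 3 h
Reagents that add atoms: none
Why: Phenoxide C-alkylation (SN2) in water, where hydrogen bonding blocks the oxygens so the soft ring carbon attacks, breaks the mirror symmetry of 1 through the dearomatised dienone 3 (its sp3 carbon is racemic and transient), which tautomerises back to the phenol, and because C3 and C5 of 1 are equivalent only one mono-C-prenyl isomer can form while the excess of 1 holds back diprenylation.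

Step 2
Reactants: 4 3-prenylphloroacetophenone
Product: 5 1-[2-hydroxy-4,6-bis(methoxymethoxy)-3-(3-methylbut-2-en-1-yl)phenyl]ethan-1-one
Conditions: MOMCl (2.1 equiv), K2CO3 (3 equiv), acetone, 0 °C to rt
Reagents that add atoms: chloromethyl methyl ether (MOMCl), COCCl
Why: In this Williamson-type O-alkylation the unchelated 4-OH reacts first and, of the two hydrogen-bonded ortho hydroxyls, the one next to H (C6) is far more accessible than the one wedged between acetyl and prenyl, so the OH that must become O1 next to the prenyl group is the one left free.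

Step 3
Reactants: 5 bis-MOM prenyl ketone
Product: 7 5,7-bis(methoxymethoxy)-8-(3-methylbut-2-en-1-yl)-4H-chromen-4-one, via enaminone 6 (not isolated)
Conditions: Me2NCH(OMe)2 (3 equiv), toluene, 95 °C, 3 h; evaporate; AcOH, 60 °C, 1 h
Reagents that add atoms: N,N-dimethylformamide dimethyl acetal, COC(OC)N(C)C
Why: Enaminone condensation of the methyl ketone followed by acid-promoted addition–elimination (oxa-Michael, loss of Me2NH) by the only free phenol closes ring C as a flat benzo-γ-pyrone and fixes the prenyl group at C8 without 6/8 ambiguity, and acetic acid is too weak to cleave aryl MOM ethers or protonate the prenyl alkene.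

Step 4
Reactants: 8 catechol (benzene-1,2-diol)
Product: 9 1,2-bis(methoxymethoxy)benzene
Conditions: NaH (2.4 equiv), DMF, 0 °C; MOMCl (2.3 equiv), 0 °C to rt
Reagents that add atoms: chloromethyl methyl ether (MOMCl), COCCl
Why: Double Williamson-type O-alkylation of the disodium catecholate installs groups that both protect the catechol and direct the lithiation in the next step.

Step 5
Reactants: 9 1,2-bis(methoxymethoxy)benzene; 2 prenyl bromide
Product: 11 1,2-bis(methoxymethoxy)-3-(3-methylbut-2-en-1-yl)benzene, via aryllithium 10 (not isolated)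
Conditions: n-BuLi (1.1 equiv), THF, 0 °C to rt, 1 h; CuI (10 mol %), 2 (1.2 equiv), -78 °C to rt
Reagents that add atoms: none
Why: Directed ortho-metalation of symmetric 9 (both ortho positions are equivalent, so a single aryllithium forms) followed by copper-assisted SN2 allylation at the primary carbon of prenyl bromide gives the linear prenyl arene and breaks the symmetry of the catechol.

Step 6
Reactants: 11 3-prenylcatechol bis-MOM ether
Product: 13 [3,4-bis(methoxymethoxy)-5-(3-methylbut-2-en-1-yl)phenyl]boronic acid, via pinacol boronate 12 (not isolated)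
Conditions: [Ir(OMe)(cod)]2 (1.5 mol %), 4,4'-di-tert-butyl-2,2'-bipyridine (3 mol %), B2pin2 (0.7 equiv), MTBE, 60 °C; evaporate; NaIO4 (3 equiv), NH4OAc (3 equiv), acetone/H2O 1:1, rt
Reagents that add atoms: bis(pinacolato)diboron, CC1(C)OB(OC1(C)C)B1OC(C)(C)C(C)(C)O1; water, O
Why: In this sterically controlled iridium-catalysed aromatic C–H borylation only C5–H of the 1,2,3-trisubstituted arene has no ortho neighbour, which is exactly the carbon para to the inner oxygen, the trisubstituted alkene is a poor partner for the catalyst, and buffered periodate cleavage of the pinacol unit frees the boronic acid without touching MOM ethers or alkene.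

Step 7
Reactants: 7 8-prenyl-5,7-bis(MOM)chromone; 13 ring B boronic acid
Product: 14 (2S)-2-[3,4-bis(methoxymethoxy)-5-(3-methylbut-2-en-1-yl)phenyl]-5,7-bis(methoxymethoxy)-8-(3-methylbut-2-en-1-yl)-2,3-dihydro-4H-chromen-4-one
Conditions: [RhCl(C2H4)2]2 (2.5 mol %), (S)-MeO-F12-BIPHEP [(S)-(6,6'-dimethoxybiphenyl-2,2'-diyl)bis(bis(3,4,5-trifluorophenyl)phosphine)] (5.5 mol %), aq KOH (0.2 equiv), 13 (2 equiv), toluene/H2O 10:1, 30 °C
Reagents that add atoms: none
Why: Key step, a Hayashi–Miyaura-type asymmetric 1,4-addition in which the aryl complex of monovalent rhodium formed from 13 inserts the C2=C3 bond of the pyrone ring and water protonates the oxa-π-allyl enolate faster than β-aryloxide elimination, so the 10-π-electron benzo-γ-pyrone is dearomatised to the dihydropyranone while the (S)-biaryl bisphosphine, as (S)-BINAP does with cyclohexenone, leaves only the Re face of C2 open and gives the 2S centre, the electron-poor phosphine keeping the metal active enough for this electron-rich enone at 30 °C and leaving MOM ethers and trisubstituted alkenes untouched.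

Step 8
Reactants: 14 (2S)-tetra-MOM flavanone
Product: 15 (2S)-2-[3,4-dihydroxy-5-(3-methylbut-2-en-1-yl)phenyl]-5,7-dihydroxy-8-(3-methylbut-2-en-1-yl)-2,3-dihydro-4H-chromen-4-one (target)
Conditions: HCl (1.25 M in MeOH), MeOH, 40 °C, Ar, 2 h
Reagents that add atoms: none
Why: Acid-catalysed acetal exchange (MOM solvolysis) is faster than protonation of a trisubstituted alkene, so all four phenols are freed without chroman formation, and since no base is present the retro-oxa-Michael/chalcone pathway that would racemise C2 stays closed.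

**Compound list**
1 | phloroacetophenone (2,4,6-trihydroxyacetophenone) | CC(=O)c1c(O)cc(O)cc1O | starting material
2 | prenyl bromide (1-bromo-3-methylbut-2-ene) | CC(C)=CCBr | starting material
3 | 2-acetyl-3,5-dihydroxy-6-(3-methylbut-2-en-1-yl)cyclohexa-2,4-dien-1-one (racemic at C6, transient) | CC(=O)C1=C(O)C=C(O)C(CC=C(C)C)C1=O | intermediate
4 | 1-[2,4,6-trihydroxy-3-(3-methylbut-2-en-1-yl)phenyl]ethan-1-one | CC(=O)c1c(O)cc(O)c(CC=C(C)C)c1O | intermediate
5 | 1-[2-hydroxy-4,6-bis(methoxymethoxy)-3-(3-methylbut-2-en-1-yl)phenyl]ethan-1-one | CC(=O)c1c(O)c(CC=C(C)C)c(OCOC)cc1OCOC | intermediate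
6 | (E)-3-(dimethylamino)-1-[2-hydroxy-4,6-bis(methoxymethoxy)-3-(3-methylbut-2-en-1-yl)phenyl]prop-2-en-1-one | CN(C)/C=C/C(=O)c1c(O)c(CC=C(C)C)c(OCOC)cc1OCOC | intermediate
7 | 5,7-bis(methoxymethoxy)-8-(3-methylbut-2-en-1-yl)-4H-chromen-4-one | O=c1ccoc2c(CC=C(C)C)c(OCOC)cc(OCOC)c12 | intermediate
8 | catechol (benzene-1,2-diol) | Oc1ccccc1O | starting material
9 | 1,2-bis(methoxymethoxy)benzene | COCOc1ccccc1OCOC | intermediate
10 | [2,3-bis(methoxymethoxy)phenyl]lithium | [Li]c1cccc(OCOC)c1OCOC | intermediate
11 | 1,2-bis(methoxymethoxy)-3-(3-methylbut-2-en-1-yl)benzene | COCOc1cccc(CC=C(C)C)c1OCOC | intermediate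
12 | 2-[3,4-bis(methoxymethoxy)-5-(3-methylbut-2-en-1-yl)phenyl]-4,4,5,5-tetramethyl-1,3,2-dioxaborolane | COCOc1cc(B2OC(C)(C)C(C)(C)O2)cc(CC=C(C)C)c1OCOC | intermediate
13 | [3,4-bis(methoxymethoxy)-5-(3-methylbut-2-en-1-yl)phenyl]boronic acid | COCOc1cc(B(O)O)cc(CC=C(C)C)c1OCOC | intermediate
14 | (2S)-2-[3,4-bis(methoxymethoxy)-5-(3-methylbut-2-en-1-yl)phenyl]-5,7-bis(methoxymethoxy)-8-(3-methylbut-2-en-1-yl)-2,3-dihydro-4H-chromen-4-one | CC(C)=CCc1cc([C@@H]2CC(=O)c3c(OCOC)cc(OCOC)c(CC=C(C)C)c3O2)cc(OCOC)c1OCOC | intermediate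
15 | (2S)-2-[3,4-dihydroxy-5-(3-methylbut-2-en-1-yl)phenyl]-5,7-dihydroxy-8-(3-methylbut-2-en-1-yl)-2,3-dihydro-4H-chromen-4-one (8,5'-diprenyleriodictyol) | CC(C)=CCc1cc([C@@H]2CC(=O)c3c(O)cc(O)c(CC=C(C)C)c3O2)cc(O)c1O | target

**Step count:** 8 steps in total. The longest linear sequence is 5 steps (1, 2, 3, 7, 8 or 4, 5, 6, 7, 8).

**Three steps most likely to fail**

Step 7.
- **Risk:** The 5-alkoxy, electron-rich chromone may react slowly. Ring opening by β-aryloxide elimination or protodeboronation of 13 may then take over, or the ee may be too low.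
- **Fallback (from 7 and 13, back at 14):** Asymmetric catalysis is replaced by a kinetic resolution. The addition is run with the much more active achiral diene complex [Rh(OH)(cod)]2 (dioxane/H2O, 40 °C) to give the racemic tetra-MOM flavanone F1. This is then submitted to asymmetric transfer hydrogenation with RuCl(p-cymene)[(R,R)-TsDPEN] in HCO2H/Et3N. The catalyst reduces the 2R ketone to the cis-(2R,4R)-flavan-4-ol F2 and leaves the 2S ketone untouched, at most 50 %. Chromatography returns the route at 14.

Step 6.
- **Risk:** Iridium hydride and pinacolborane may hydroborate or isomerise the prenyl alkene.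
- **Fallback (from 9 through its lithio derivative 10, back at 14):** The alkene is introduced only after the boron chemistry.
  - Quenching 10 with I2 gives 1-iodo-2,3-bis(methoxymethoxy)benzene F3.
  - The same iridium-catalysed borylation, now alkene-free, gives the iodoaryl pinacol boronate F4.
  - NaIO4/NH4OAc cleavage gives [3-iodo-4,5-bis(methoxymethoxy)phenyl]boronic acid F5.
  - The asymmetric 1,4-addition of step 7 to chromone 7 gives the (2S)-5'-iodo flavanone F6.
  - A Stille coupling with tributyl(3-methylbut-2-en-1-yl)stannane under the zerovalent palladium catalyst Pd(PPh3)4 (DMF, 80 °C) installs the ring B prenyl group and returns the route at 14.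

Step 8.
- **Risk:** Brønsted acid may close a freed phenol onto its ortho prenyl group to give a dimethylchroman, and the catechol may oxidise in air.
- **Fallback (from 14, back at 15):** Acid solvolysis is replaced by a protecting-group exchange. TESOTf with 2,2'-bipyridyl in MeCN (0 °C to rt) converts the four aryl MOM ethers under non-acidic conditions into the (2S)-tetrakis(triethylsilyl) ether F7. This ether is cleaved with Et3N·3HF in THF at 0 °C, which is neither basic nor strongly acidic.

**Further compounds**
F1 | step 7 | racemic 2-[3,4-bis(methoxymethoxy)-5-(3-methylbut-2-en-1-yl)phenyl]-5,7-bis(methoxymethoxy)-8-(3-methylbut-2-en-1-yl)-2,3-dihydro-4H-chromen-4-one | CC(C)=CCc1cc(C2CC(=O)c3c(OCOC)cc(OCOC)c(CC=C(C)C)c3O2)cc(OCOC)c1OCOC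
F2 | step 7 | (2R,4R)-2-[3,4-bis(methoxymethoxy)-5-(3-methylbut-2-en-1-yl)phenyl]-5,7-bis(methoxymethoxy)-8-(3-methylbut-2-en-1-yl)chroman-4-ol | CC(C)=CCc1cc([C@H]2C[C@@H](O)c3c(OCOC)cc(OCOC)c(CC=C(C)C)c3O2)cc(OCOC)c1OCOC
F3 | step 6 | 1-iodo-2,3-bis(methoxymethoxy)benzene | COCOc1cccc(I)c1OCOC
F4 | step 6 | 2-[3-iodo-4,5-bis(methoxymethoxy)phenyl]-4,4,5,5-tetramethyl-1,3,2-dioxaborolane | COCOc1cc(B2OC(C)(C)C(C)(C)O2)cc(I)c1OCOC
F5 | step 6 | [3-iodo-4,5-bis(methoxymethoxy)phenyl]boronic acid | COCOc1cc(B(O)O)cc(I)c1OCOC
F6 | step 6 | (2S)-2-[3-iodo-4,5-bis(methoxymethoxy)phenyl]-5,7-bis(methoxymethoxy)-8-(3-methylbut-2-en-1-yl)-2,3-dihydro-4H-chromen-4-one | COCOc1cc([C@@H]2CC(=O)c3c(OCOC)cc(OCOC)c(CC=C(C)C)c3O2)cc(I)c1OCOC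
F7 | step 8 | (2S)-2-[3-(3-methylbut-2-en-1-yl)-4,5-bis(triethylsilyloxy)phenyl]-8-(3-methylbut-2-en-1-yl)-5,7-bis(triethylsilyloxy)-2,3-dihydro-4H-chromen-4-one | CC(C)=CCc1cc([C@@H]2CC(=O)c3c(O[Si](CC)(CC)CC)cc(O[Si](CC)(CC)CC)c(CC=C(C)C)c3O2)cc(O[Si](CC)(CC)CC)c1O[Si](CC)(CC)CC
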